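**Retrosynthetic overview** (flavone numbering)

- Feature: in ring A, C8a (bearing O1) lies para to the C6 methoxy and the C7 methoxy sits beside C6. The chain carbon C4 hangs on C4a ortho to O1, and C5 and C8 carry only hydrogen. Ring A is therefore a 2-alkyl-4,5-dimethoxyphenol, the 4-methoxyphenol pattern that a Dötz benzannulation produces.
- Ring C is opened first at O1–C2 to an o-hydroxyaryl ynone, which is traced back through its propargylic carbinol to the silyl ether.
- Ring A is then cut at C5–C6, C4a–C8a and C8–C8a into three pieces: the methoxy(1-methoxyvinyl)carbene ligand on Cr(CO)5 (C6, C7, C8), one CO ligand (C8a and O1), and the terminal alkyne (C5, C4a) of a skipped diyne that already holds C4, C3, C2 and ring B.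
- The diyne comes from the ring B acetylene by formylation, ethynyl Grignard addition and silylation. The carbene complex comes from methyl vinyl ether and Cr(CO)6.
- Order of rings: ring B is bought, ring A is made in step 5, ring C in step 8.

Key step: step 5

Remark: the target has no stereocentre. The carbinol carbon C4 of 10 to 14 is carried as a racemate because it ends as the carbonyl carbon. In the SMILES of chromium compounds a CO ligand is written =C=O and the η6 bond of 12 as a dot.

**Step 1**
Reactants: 1 methyl vinyl ether; 2 chromium hexacarbonyl, Cr(CO)6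
Product: 5 pentacarbonyl[methoxy(1-methoxyvinyl)carbene]chromium, via 1-methoxyvinyllithium 3 (not isolated), via lithium pentacarbonyl(2-methoxyacryloyl)chromate 4 (not isolated)
Conditions: 1 (excess), t-BuLi, THF/pentane, −78 → 0 °C; Cr(CO)6, Et2O, 0 °C → rt; solvent removed; Me3OBF4, dry CH2Cl2, 0 °C; quick silica filtration under Ar, stored cold
Reagents that add atoms: trimethyloxonium tetrafluoroborate, C[O+](C)C.F[B-](F)(F)F
Why: Fischer carbene synthesis, in which oxygen-directed α-lithiation of the enol ether gives 3, this adds to a CO ligand of Cr(CO)6 to give acylmetalate 4, and the hard oxonium salt methylates the acyl oxygen under anhydrous conditions that spare the enol ether.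

**Step 2**
Reactants: 6 5-ethynyl-1,2,3-trimethoxybenzene
Product: 8 3-(3,4,5-trimethoxyphenyl)prop-2-ynal, via lithium (3,4,5-trimethoxyphenyl)acetylide 7 (not isolated)
Conditions: n-BuLi, THF, −40 °C; DMF, −40 °C → rt; inverse quench into aq KH2PO4/MTBE, 5 °C
Reagents that add atoms: N,N-dimethylformamide, CN(C)C=O
Why: Formylation of a lithium acetylide with DMF, where the buffered inverse quench keeps the released dimethylamine protonated so that it cannot add to the ynal.

**Step 3**
Reactants: 8 3-(3,4,5-trimethoxyphenyl)prop-2-ynal; 9 ethynylmagnesium bromide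
Product: 10 1-(3,4,5-trimethoxyphenyl)penta-1,4-diyn-3-ol (racemic)
Conditions: HC≡CMgBr (0.5 M in THF), THF, −20 → 0 °C; sat. aq NH4Cl
Reagents that add atoms: none
Why: Grignard 1,2-addition of an alkynyl nucleophile to an ynal, which goes to the carbonyl and not to the triple bond; the carbinol centre forms as a racemate and is erased in step 7.

**Step 4**
Reactants: 10 1-(3,4,5-trimethoxyphenyl)penta-1,4-diyn-3-ol
Product: 11 tert-butyldimethylsilyl ether of 1-(3,4,5-trimethoxyphenyl)penta-1,4-diyn-3-ol (racemic)
Conditions: TBSCl, imidazole, DMF, 0 °C → rt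
Reagents that add atoms: tert-butyldimethylsilyl chloride, CC(C)(C)[Si](C)(C)Cl
Why: Imidazole-promoted O-silylation of a secondary alcohol, with a base too weak to isomerise the skipped diyne to an allenyne; the silyl ether removes a hydroxyl that could otherwise trap the ketene intermediate of step 5.

**Step 5**
Reactants: 5 pentacarbonyl[methoxy(1-methoxyvinyl)carbene]chromium; 11 tert-butyldimethylsilyl ether of 1-(3,4,5-trimethoxyphenyl)penta-1,4-diyn-3-ol
Product: 13 2-[1-(tert-butyldimethylsilyloxy)-3-(3,4,5-trimethoxyphenyl)prop-2-ynyl]-4,5-dimethoxyphenol (racemic), via tricarbonylchromium-bound phenol 12 (not isolated)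
Conditions: 5 (1.0 equiv), 11 (1.1 equiv), degassed THF (0.1 M), Ar, 50 °C, 16 h; then Et2O, air, daylight, rt; filtration through silica
Reagents that add atoms: none
Why: Heating expels one cis CO from the zerovalent chromium complex 5, the terminal triple bond of 11 takes the free site and inserts into Cr=C with its CH end bonding to the carbene carbon (C5–C6), a CO ligand migrates onto the new carbene carbon to give a chromium-bound dienylketene (C4a–C8a), and ring closure plus enolisation leaves the phenol as its Cr(CO)3 complex 12, which air then demetalates. The closest known reaction type is the Dötz benzannulation of alkenyl(methoxy)carbene chromium complexes with terminal alkynes, which tolerates propargylic silyl ethers and is known for cyclic 1-alkoxyalkenyl complexes (dihydropyranyl and glycal-derived), the nearest relatives of 5. Ring A closes by a six-electron electrocyclisation of the dienylketene in which the ketene carbon C8a bonds to the vinyl CH2 terminus C8, so that the carbene methoxy ends on C6, the vinyl methoxy on C7 and the former CO oxygen becomes the C8a hydroxyl, the later O1. No stereocentre of the target is at stake, since the carbinol carbon stays racemic and the planar chirality of 12 disappears with the metal. Regioselectivity (chain on C4a beside the hydroxyl, hydrogen on C5) follows from the steric bias of the insertion, which keeps the larger alkyne substituent away from the carbene carbon and next to the incoming CO and is practically complete for terminal alkynes. Site selectivity rests on the internal triple bond being flanked by an aryl ring and by the silyloxy-bearing carbon and so binding more slowly to the 16-electron Cr(CO)4 carbene, on 5 being the limiting partner so that no second annulation follows, and on the one-carbon spacer, which rules out an intramolecular second insertion because that would need a three- or four-membered ring.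

**Step 6**
Reactants: 13 2-[1-(tert-butyldimethylsilyloxy)-3-(3,4,5-trimethoxyphenyl)prop-2-ynyl]-4,5-dimethoxyphenol
Product: 14 2-[1-hydroxy-3-(3,4,5-trimethoxyphenyl)prop-2-ynyl]-4,5-dimethoxyphenol (racemic)
Conditions: Bu4NF, AcOH (1:1), THF, 0 °C → rt; used promptly
Reagents that add atoms: none
Why: Fluoride-driven cleavage of the Si–O bond, with acetic acid buffering to keep phenoxide and alkoxide levels low so that neither propargyl–allene isomerisation nor quinone methide formation sets in.

**Step 7**
Reactants: 14 2-[1-hydroxy-3-(3,4,5-trimethoxyphenyl)prop-2-ynyl]-4,5-dimethoxyphenol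
Product: 15 1-(2-hydroxy-4,5-dimethoxyphenyl)-3-(3,4,5-trimethoxyphenyl)prop-2-yn-1-one
Conditions: activated MnO2 (excess), CH2Cl2, 0 °C → rt
Reagents that add atoms: none
Why: MnO2 oxidation of a carbinol that is both benzylic and propargylic, a neutral heterogeneous method established for 1-(2-hydroxyaryl)prop-2-yn-1-ols, and the product phenol is stabilised by its hydrogen bond to the new carbonyl.

**Step 8**
Reactants: 15 1-(2-hydroxy-4,5-dimethoxyphenyl)-3-(3,4,5-trimethoxyphenyl)prop-2-yn-1-one
Product: 17 prosogerin C (6,7-dimethoxy-2-(3,4,5-trimethoxyphenyl)-4H-chromen-4-one), via diethylamino enone 16 (not isolated)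
Conditions: Et2NH (5 equiv), EtOH, rt → 78 °C
Reagents that add atoms: none
Why: Aza-Michael addition of the secondary amine to the ynone gives enaminone 16, whose only electrophilic carbon within reach of the phenol is C2, so oxa-Michael addition and β-elimination of diethylamine (a 6-endo closure overall, the known amine-mediated flavone synthesis from o-hydroxyaryl ynones) form O1–C2 and shut off the 5-exo path to the aurone.

**Compound list**

1 | methyl vinyl ether | C=COC | starting material
2 | chromium hexacarbonyl, Cr(CO)6 | O=C=[Cr](=C=O)(=C=O)(=C=O)(=C=O)=C=O | starting material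
3 | 1-methoxyvinyllithium | [Li]C(=C)OC | intermediate
4 | lithium pentacarbonyl(2-methoxyacryloyl)chromate | [Li+].C=C(OC)C(=O)[Cr-](=C=O)(=C=O)(=C=O)(=C=O)=C=O | intermediate
5 | pentacarbonyl[methoxy(1-methoxyvinyl)carbene]chromium | C=C(OC)C(OC)=[Cr](=C=O)(=C=O)(=C=O)(=C=O)=C=O | intermediate
6 | 5-ethynyl-1,2,3-trimethoxybenzene | C#Cc1cc(OC)c(OC)c(OC)c1 | starting material
7 | lithium (3,4,5-trimethoxyphenyl)acetylide | [Li]C#Cc1cc(OC)c(OC)c(OC)c1 | intermediate
8 | 3-(3,4,5-trimethoxyphenyl)prop-2-ynal | O=CC#Cc1cc(OC)c(OC)c(OC)c1 | intermediate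
9 | ethynylmagnesium bromide | C#C[Mg]Br | starting material
10 | 1-(3,4,5-trimethoxyphenyl)penta-1,4-diyn-3-ol (racemic) | C#CC(O)C#Cc1cc(OC)c(OC)c(OC)c1 | intermediate
11 | tert-butyldimethylsilyl ether of 1-(3,4,5-trimethoxyphenyl)penta-1,4-diyn-3-ol (racemic) | C#CC(O[Si](C)(C)C(C)(C)C)C#Cc1cc(OC)c(OC)c(OC)c1 | intermediate
12 | tricarbonyl{η6-2-[1-(tert-butyldimethylsilyloxy)-3-(3,4,5-trimethoxyphenyl)prop-2-ynyl]-4,5-dimethoxyphenol}chromium (ring A bound, diastereomer mixture) | COc1cc(O)c(C(O[Si](C)(C)C(C)(C)C)C#Cc2cc(OC)c(OC)c(OC)c2)cc1OC.O=C=[Cr](=C=O)=C=O | intermediate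
13 | 2-[1-(tert-butyldimethylsilyloxy)-3-(3,4,5-trimethoxyphenyl)prop-2-ynyl]-4,5-dimethoxyphenol (racemic) | COc1cc(O)c(C(O[Si](C)(C)C(C)(C)C)C#Cc2cc(OC)c(OC)c(OC)c2)cc1OC | intermediate
14 | 2-[1-hydroxy-3-(3,4,5-trimethoxyphenyl)prop-2-ynyl]-4,5-dimethoxyphenol (racemic) | COc1cc(O)c(C(O)C#Cc2cc(OC)c(OC)c(OC)c2)cc1OC | intermediate
15 | 1-(2-hydroxy-4,5-dimethoxyphenyl)-3-(3,4,5-trimethoxyphenyl)prop-2-yn-1-one | COc1cc(O)c(C(=O)C#Cc2cc(OC)c(OC)c(OC)c2)cc1OC | intermediate
16 | (E)-3-(diethylamino)-1-(2-hydroxy-4,5-dimethoxyphenyl)-3-(3,4,5-trimethoxyphenyl)prop-2-en-1-one (geometry without consequence) | CCN(CC)/C(=C/C(=O)c1cc(OC)c(OC)cc1O)c1cc(OC)c(OC)c(OC)c1 | intermediate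
17 | prosogerin C | COc1cc2oc(-c3cc(OC)c(OC)c(OC)c3)cc(=O)c2cc1OC | target

**Total step count:** 8. **Longest linear sequence:** 7 (steps 2 to 8, from 6).

**Steps most likely to fail**

1. **Step 5.** The carbene may also insert at the internal triple bond, a second annulation may follow on the product, or the terminal alkyne may oligomerise faster than CO insertion takes place.
 - The fallback sets out from 5 (with 7 made from 6 as in step 2) and comes back at 14.
 - The benzannulation is run on an alkyne that has only one triple bond, commercial 3,3-diethoxyprop-1-yne, in THF at 50 °C. This should give tricarbonyl[η6-2-(diethoxymethyl)-4,5-dimethoxyphenol]chromium F1.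
 - Air releases 2-(diethoxymethyl)-4,5-dimethoxyphenol F2, and aqueous oxalic acid in THF unmasks 2-hydroxy-4,5-dimethoxybenzaldehyde F3.
 - Two equivalents of 7 in THF at −78 → 0 °C (the first acting as base for the phenol) add to the aldehyde to give 14.
 - Ring A is still built through the same three bonds, but the ring B alkyne arrives only after chromium has left, so no site selectivity is needed.

2. **Step 1.** Acid traces from the oxonium salt may cleave the enol ether, O-methylation of the crude lithium salt may stall, or the complex may decay during purification.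
 - The fallback sets out from 4 and comes back at 5.
 - Cation exchange with aqueous Me4NBr gives the isolable, recrystallisable tetramethylammonium pentacarbonyl(2-methoxyacryloyl)chromate F4.
 - Acetyl bromide in CH2Cl2 at −40 °C converts it into pentacarbonyl[acetoxy(1-methoxyvinyl)carbene]chromium F5.
 - Methanol added at −40 °C displaces acetate at the carbene carbon to give 5.
 - The methoxy group thus enters by nucleophilic substitution on an acyloxycarbene instead of by electrophilic methylation.

3. **Step 7.** The oxidant may attack the electron-rich free phenol in competition with the carbinol, or the highly activated benzylic carbinol may ionise on the oxide surface.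
 - The fallback sets out from 13, bypasses 14 and comes back at 15.
 - The phenol is capped first (MOMCl, i-Pr2NEt, CH2Cl2) to give the methoxymethyl ether of 13 F6.
 - Bu4NF in THF frees 1-[4,5-dimethoxy-2-(methoxymethoxy)phenyl]-3-(3,4,5-trimethoxyphenyl)prop-2-yn-1-ol F7.
 - Dess–Martin periodinane with NaHCO3 in CH2Cl2, now safe in the absence of a free phenol, gives 1-[4,5-dimethoxy-2-(methoxymethoxy)phenyl]-3-(3,4,5-trimethoxyphenyl)prop-2-yn-1-one F8.
 - Aqueous HCl in i-PrOH/THF removes the acetal ortho to the carbonyl to give 15.

**Further compounds**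

F1 | step 5 | tricarbonyl[η6-2-(diethoxymethyl)-4,5-dimethoxyphenol]chromium | CCOC(OCC)c1cc(OC)c(OC)cc1O.O=C=[Cr](=C=O)=C=O
F2 | step 5 | 2-(diethoxymethyl)-4,5-dimethoxyphenol | CCOC(OCC)c1cc(OC)c(OC)cc1O
F3 | step 5 | 2-hydroxy-4,5-dimethoxybenzaldehyde | COc1cc(O)c(C=O)cc1OC
F4 | step 1 | tetramethylammonium pentacarbonyl(2-methoxyacryloyl)chromate | C[N+](C)(C)C.C=C(OC)C(=O)[Cr-](=C=O)(=C=O)(=C=O)(=C=O)=C=O
F5 | step 1 | pentacarbonyl[acetoxy(1-methoxyvinyl)carbene]chromium | CC(=O)OC(C(=C)OC)=[Cr](=C=O)(=C=O)(=C=O)(=C=O)=C=O
F6 | step 7 | methoxymethyl ether of 13 (racemic) | COCOc1cc(OC)c(OC)cc1C(O[Si](C)(C)C(C)(C)C)C#Cc1cc(OC)c(OC)c(OC)c1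
F7 | step 7 | 1-[4,5-dimethoxy-2-(methoxymethoxy)phenyl]-3-(3,4,5-trimethoxyphenyl)prop-2-yn-1-ol (racemic) | COCOc1cc(OC)c(OC)cc1C(O)C#Cc1cc(OC)c(OC)c(OC)c1
F8 | step 7 | 1-[4,5-dimethoxy-2-(methoxymethoxy)phenyl]-3-(3,4,5-trimethoxyphenyl)prop-2-yn-1-one | COCOc1cc(OC)c(OC)cc1C(=O)C#Cc1cc(OC)c(OC)c(OC)c1
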